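Ring C is cut at O1–C2 and C3–C4, the two bonds that flank the spiro carbon C3. This pattern is what an ortho-quinone methide of ring A leaves when it adds across an exocyclic enol ether on the four-membered ring D. One inverse-demand [4+2] step therefore closes ring C, forms both bonds and sets C3, with a trans-2-phenylcyclohexyl group on the enol oxygen choosing the face. The precursors are the O-Boc salicyl alcohol of ring A and the geometrically pure alkoxymethylidene benzocyclobutene. Afterwards the acetal carbon C2 is reduced to CH2 and benzylic C4 is oxidised to the ketone.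

Key step: step 6

Numbering used: chroman numbering (O1, C2, C3, C4) for ring C; ring A is the dimethoxybenzo ring of the chromanone, ring D the cyclobutene, ring B the veratrole ring fused to ring D.

Assumption: the sense of induction is taken from the usual shielding model for trans-2-phenylcyclohexyl enol ethers (s-trans O–CH=C conformer, carbinol C–H in the enol plane, attack on the face away from the phenyl ring). On that model the (1S,2R)-alcohol is the enantiomer that leads to the (S)-configured spiro carbon of the target; its antipode would give the mirror-image spiro centre.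

Step 1
Reactants: 1 4-bromoveratrole; 2 ketene diethyl acetal
Product: 5 4,5-dimethoxybicyclo[4.2.0]octa-1,3,5-trien-7-one, via dimethoxybenzyne 3 (not isolated), via diethyl acetal 4 (not isolated)
Conditions: NaNH2, THF, reflux; then 1 M HCl, THF, rt
Reagents that add atoms: water, O
Why: Aryne–ketene acetal [2+2] cycloaddition followed by acetal hydrolysis: amide removes the proton between Br and OMe, the acetal CH2 attacks the aryne carbon remote from the methoxy group so that the aryl anion sits next to it, and ring closure places the masked carbonyl carbon beside the methoxy-bearing carbon, as ring D of the target requires.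

Step 2
Reactants: 6 (1S,2R)-trans-2-phenylcyclohexanol
Product: 8 triphenyl({[(1S,2R)-2-phenylcyclohexyl]oxy}methyl)phosphonium chloride, via chloromethyl ether 7 (not isolated)
Conditions: (CH2O)n, Me3SiCl, CH2Cl2, rt; evaporate; PPh3, toluene, 50 °C
Reagents that add atoms: paraformaldehyde (formaldehyde unit), C=O; chlorotrimethylsilane, C[Si](C)(C)Cl; triphenylphosphine, c1ccc(cc1)P(c1ccccc1)c1ccccc1
Why: Chloromethylation of the secondary alcohol followed by SN2 quaternisation of the phosphine by the reactive alpha-chloro ether; neither carbinol stereocentre is touched, and the hazardous chloromethyl ether is used crude.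

Step 3
Reactants: 8 triphenyl({[(1S,2R)-2-phenylcyclohexyl]oxy}methyl)phosphonium chloride; 5 4,5-dimethoxybicyclo[4.2.0]octa-1,3,5-trien-7-one
Product: 10 (8E)-2,3-dimethoxy-8-({[(1S,2R)-2-phenylcyclohexyl]oxy}methylidene)bicyclo[4.2.0]octa-1,3,5-triene (exocyclic enol ether of 5, oxygen cis to the ring CH2), via ylide 9 (not isolated)
Conditions: 8, KN(SiMe3)2, THF, −78 → 0 °C; then 5, −78 °C → rt; Et3N-deactivated silica
Reagents that add atoms: none
Why: Wittig alkoxymethylenation of a ketone that cannot enolise without becoming antiaromatic; the bulky alkoxy group should settle on the CH2 side, away from the aryl carbon flanked by a methoxy group, and any minor isomer is removed by chromatography on base-washed silica.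

Step 4
Reactants: 11 2-hydroxy-4,6-dimethoxybenzaldehyde
Product: 12 tert-butyl (2-formyl-3,5-dimethoxyphenyl) carbonate
Conditions: Boc2O, i-Pr2NEt, DMAP (cat.), CH2Cl2, 0 °C → rt
Reagents that add atoms: di-tert-butyl dicarbonate, CC(C)(C)OC(=O)OC(=O)OC(C)(C)C
Why: DMAP-catalysed O-acylation of the phenol, which is the only acidic site.

Step 5
Reactants: 12 tert-butyl (2-formyl-3,5-dimethoxyphenyl) carbonate
Product: 13 tert-butyl [2-(hydroxymethyl)-3,5-dimethoxyphenyl] carbonate
Conditions: BH3·THF, THF, −10 → 0 °C; pH 7 buffer
Reagents that add atoms: none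
Why: Borane reduction of the aldehyde passes through a neutral borate ester and never a free alkoxide, so the carbonate cannot migrate and release the quinone methide early, as a borohydride reduction would risk; the acid-sensitive benzylic alcohol is worked up neutral and used promptly.

Step 6
Reactants: 13 tert-butyl [2-(hydroxymethyl)-3,5-dimethoxyphenyl] carbonate; 10 (8E)-2,3-dimethoxy-8-({[(1S,2R)-2-phenylcyclohexyl]oxy}methylidene)bicyclo[4.2.0]octa-1,3,5-triene
Product: 16 (2'R,7S)-4,5,5',7'-tetramethoxy-2'-{[(1S,2R)-2-phenylcyclohexyl]oxy}spiro[bicyclo[4.2.0]octa-1,3,5-triene-7,3'-chromane], via benzylic carbonate 14 (not isolated), via ortho-quinone methide 15 (not isolated)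
Conditions: 10 (1 equiv), 13 (2 equiv), t-BuMgCl (1.05 equiv per 13, slow addition), Et2O, −78 °C → rt
Reagents that add atoms: none
Why: The Grignard base deprotonates the benzylic OH, the alkoxide takes the Boc group from the phenol oxygen through a six-membered transition state (14), and the magnesium phenoxide expels tert-butyl carbonate to give the quinone methide 15; its exocyclic CH2 is then attacked by the electron-rich ring carbon of 10 while the enol CH closes on the quinone oxygen in a concerted, asynchronous inverse-demand hetero-Diels–Alder reaction that restores the aromaticity of ring A. The closest known reaction type is the low-temperature anionic generation of ortho-quinone methides from O-Boc salicyl alcohols and their diastereoselective [4+2] addition to enol ethers of trans-2-phenylcyclohexanol, here asked to accept a more hindered, doubly substituted enol terminus. Ring C is closed by intermolecular [4+2] cycloaddition, forming C3–C4 and O1–C2 in one operation. Two stereocentres arise: suprafacial addition to the single E isomer ties the acetal carbon C2 to the spiro carbon C3, and the absolute sense comes from the auxiliary, whose phenyl ring screens one face of the s-trans enol ether (the s-cis conformer is excluded by the clash between the auxiliary and the ring CH2), so that the heterodiene should add to the Re face of the enol CH and give (S)-C3. Regiochemistry is secured by polarity; endo or exo approach is irrelevant because the methide carbon is unsubstituted. The step also needs cross-addition to outrun self-condensation of 15 and conjugate addition of the Grignard reagent, which slow generation from an excess of 13 with no surplus t-BuMgCl is meant to ensure.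

Step 7
Reactants: 16 (2'R,7S)-4,5,5',7'-tetramethoxy-2'-{[(1S,2R)-2-phenylcyclohexyl]oxy}spiro[bicyclo[4.2.0]octa-1,3,5-triene-7,3'-chromane]
Product: 17 (7S)-4,5,5',7'-tetramethoxyspiro[bicyclo[4.2.0]octa-1,3,5-triene-7,3'-chromane]
Conditions: Et3SiH (excess), BF3·OEt2, CH2Cl2, −78 → −30 °C
Reagents that add atoms: none
Why: Ionic hydrogenation of a mixed acetal: BF3 ionises the more basic exocyclic alkoxy group, and the cyclic oxocarbenium ion is reduced at once by the silane, which turns C2 into CH2 and frees the auxiliary for recovery; the quaternary C3 is not involved, and low temperature with excess silane is chosen so that hydride capture precedes any shift of the strained ring.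

Step 8
Reactants: 17 (7S)-4,5,5',7'-tetramethoxyspiro[bicyclo[4.2.0]octa-1,3,5-triene-7,3'-chromane]
Product: 19 (7S)-4,5,5',7'-tetramethoxyspiro[bicyclo[4.2.0]octa-1,3,5-triene-7,3'-chroman]-4'-one (CNP0192565.1), via benzylic alcohol 18 (not isolated)
Conditions: DDQ (2.5 equiv), CH2Cl2/H2O, 0 °C → rt
Reagents that add atoms: water, O
Why: DDQ benzylic oxidation: hydride abstraction from C4 gives a cation stabilised by O1 and by the 5- and 7-methoxy groups, water captures it, and a second equivalent oxidises the electron-rich benzylic alcohol to the aryl ketone. The CH2 of ring D is spared because its cation would be a strained benzocyclobutenyl ion on a less activated ring, and the quaternary C3 rules out dehydrogenation to a chromene.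

Compound list
1 | 4-bromoveratrole (4-bromo-1,2-dimethoxybenzene) | COc1ccc(Br)cc1OC | starting material
2 | ketene diethyl acetal (1,1-diethoxyethene) | C=C(OCC)OCC | starting material
3 | 3,4-dimethoxybenzyne (1,2-didehydro-3,4-dimethoxybenzene) | COC1=C(OC)C#CC=C1 | intermediate
4 | 7,7-diethoxy-4,5-dimethoxybicyclo[4.2.0]octa-1,3,5-triene | CCOC1(OCC)Cc2ccc(OC)c(OC)c21 | intermediate
5 | 4,5-dimethoxybicyclo[4.2.0]octa-1,3,5-trien-7-one (carbonyl carbon on the aromatic carbon next to a methoxy group) | O=C1Cc2ccc(OC)c(OC)c21 | intermediate
6 | (1S,2R)-trans-2-phenylcyclohexanol | O[C@H]1CCCC[C@@H]1c1ccccc1 | starting material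
7 | (1S,2R)-1-(chloromethoxy)-2-phenylcyclohexane | ClCO[C@H]1CCCC[C@@H]1c1ccccc1 | intermediate
8 | triphenyl({[(1S,2R)-2-phenylcyclohexyl]oxy}methyl)phosphonium chloride | [Cl-].c1ccccc1[P+](c1ccccc1)(c1ccccc1)CO[C@H]1CCCC[C@@H]1c1ccccc1 | intermediate
9 | triphenyl({[(1S,2R)-2-phenylcyclohexyl]oxy}methylidene)phosphorane | c1ccccc1P(c1ccccc1)(c1ccccc1)=CO[C@H]1CCCC[C@@H]1c1ccccc1 | intermediate
10 | (8E)-2,3-dimethoxy-8-({[(1S,2R)-2-phenylcyclohexyl]oxy}methylidene)bicyclo[4.2.0]octa-1,3,5-triene (oxygen cis to the ring CH2) | O(/C=C1\Cc2ccc(OC)c(OC)c21)[C@H]1CCCC[C@@H]1c1ccccc1 | intermediate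
11 | 2-hydroxy-4,6-dimethoxybenzaldehyde | COc1cc(O)c(C=O)c(OC)c1 | starting material
12 | tert-butyl (2-formyl-3,5-dimethoxyphenyl) carbonate | COc1cc(OC(=O)OC(C)(C)C)c(C=O)c(OC)c1 | intermediate
13 | tert-butyl [2-(hydroxymethyl)-3,5-dimethoxyphenyl] carbonate | COc1cc(OC(=O)OC(C)(C)C)c(CO)c(OC)c1 | intermediate
14 | tert-butyl (2-hydroxy-4,6-dimethoxyphenyl)methyl carbonate (present as its magnesium phenoxide) | COc1cc(O)c(COC(=O)OC(C)(C)C)c(OC)c1 | intermediate
15 | 3,5-dimethoxy-6-methylidenecyclohexa-2,4-dien-1-one | C=C1C(=O)C=C(OC)C=C1OC | intermediate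
16 | (2'R,7S)-4,5,5',7'-tetramethoxy-2'-{[(1S,2R)-2-phenylcyclohexyl]oxy}spiro[bicyclo[4.2.0]octa-1,3,5-triene-7,3'-chromane] | COc1cc(OC)c2c(c1)O[C@@H](O[C@H]1CCCC[C@@H]1c1ccccc1)[C@@]1(Cc3ccc(OC)c(OC)c31)C2 | intermediate
17 | (7S)-4,5,5',7'-tetramethoxyspiro[bicyclo[4.2.0]octa-1,3,5-triene-7,3'-chromane] | COc1cc(OC)c2c(c1)OC[C@@]1(Cc3ccc(OC)c(OC)c31)C2 | intermediate
18 | (7S)-4,5,5',7'-tetramethoxyspiro[bicyclo[4.2.0]octa-1,3,5-triene-7,3'-chroman]-4'-ol (either C4' epimer) | COc1cc(OC)c2c(c1)OC[C@@]1(Cc3ccc(OC)c(OC)c31)C2O | intermediate
19 | (7S)-4,5,5',7'-tetramethoxyspiro[bicyclo[4.2.0]octa-1,3,5-triene-7,3'-chroman]-4'-one | COc1cc(OC)c2c(c1)OC[C@@]1(Cc3ccc(OC)c(OC)c31)C2=O | target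

Total step count: 8. Longest linear sequence: 5 steps (for example 1 → 5 → 10 → 16 → 17 → 19, steps 1, 3, 6, 7 and 8).

Steps most likely to fail

Step 6. The quinone methide may be consumed by self-condensation faster than the hindered, doubly substituted enol terminus can trap it. Facial selectivity may also be poor, because the first bond forms at the carbon remote from the auxiliary. The fallback gives up auxiliary control and resolves instead. It sets out from 5 and 13. Wittig reaction of 5 with (methoxymethyl)triphenylphosphonium chloride and KN(SiMe3)2 gives 2,3-dimethoxy-8-(methoxymethylidene)bicyclo[4.2.0]octa-1,3,5-triene F1, whose double-bond geometry no longer matters. This small, cheap enol ether is used in large excess in the same t-BuMgCl-triggered cycloaddition with 13 to give the racemic 2'-methoxy spiro acetal F2. Et3SiH with BF3·OEt2 reduces it to the racemic spiro chroman F3. Preparative chromatography on a chiral stationary phase then delivers the (7S) enantiomer, and the route is rejoined at 17.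

Step 3. The basic ylide may open the strained ketone, or the two double-bond isomers may form together and prove inseparable without hydrolysing the acid-labile enol ether. The fallback makes the enol C–O bond instead of the C=C bond with the auxiliary in place. It sets out from 5 and 6. Wittig iodomethylenation of 5 (the ylide from (iodomethyl)triphenylphosphonium iodide and NaN(SiMe3)2, THF, −78 °C) gives a robust vinyl iodide whose isomers can be separated on ordinary silica. The isomer with iodine cis to the ring CH2, (8E)-8-(iodomethylidene)-2,3-dimethoxybicyclo[4.2.0]octa-1,3,5-triene F4, is coupled with 6 in an Ullmann-type vinylation (CuI, 3,4,7,8-tetramethyl-1,10-phenanthroline, Cs2CO3, toluene, 80 °C). This coupling retains alkene geometry and returns to the route at 10.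

Step 7. The Lewis acid may ionise the endocyclic aryl C2–O1 bond, so that hydride delivery gives a ring-opened ether, or the oxocarbenium ion beside the four-membered ring may undergo Wagner–Meerwein ring expansion before it is reduced. The fallback never delivers hydride to a cation. It sets out from 16. Mild aqueous acid (camphorsulfonic acid, THF/H2O) hydrolyses the acetal to the lactol (7S)-4,5,5',7'-tetramethoxyspiro[bicyclo[4.2.0]octa-1,3,5-triene-7,3'-chroman]-2'-ol F5; either mode of C–O cleavage ends in this compound, and the auxiliary is recovered. NaBH4 in MeOH reduces the open hydroxy-aldehyde form to the diol 2-{[(7S)-7-(hydroxymethyl)-4,5-dimethoxybicyclo[4.2.0]octa-1,3,5-trien-7-yl]methyl}-3,5-dimethoxyphenol F6. An intramolecular Mitsunobu etherification (PPh3, diisopropyl azodicarboxylate, THF) closes ring C again and rejoins the route at 17.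

Further compounds
F1 | step 6 | 2,3-dimethoxy-8-(methoxymethylidene)bicyclo[4.2.0]octa-1,3,5-triene (either double-bond isomer) | COC=C1Cc2ccc(OC)c(OC)c21
F2 | step 6 | racemic 2',4,5,5',7'-pentamethoxyspiro[bicyclo[4.2.0]octa-1,3,5-triene-7,3'-chromane] (diastereomer mixture) | COc1cc(OC)c2c(c1)OC(OC)C1(Cc3ccc(OC)c(OC)c31)C2
F3 | step 6 | racemic 4,5,5',7'-tetramethoxyspiro[bicyclo[4.2.0]octa-1,3,5-triene-7,3'-chromane] | COc1cc(OC)c2c(c1)OCC1(Cc3ccc(OC)c(OC)c31)C2
F4 | step 3 | (8E)-8-(iodomethylidene)-2,3-dimethoxybicyclo[4.2.0]octa-1,3,5-triene (iodine cis to the ring CH2) | I/C=C1\Cc2ccc(OC)c(OC)c21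
F5 | step 7 | (7S)-4,5,5',7'-tetramethoxyspiro[bicyclo[4.2.0]octa-1,3,5-triene-7,3'-chroman]-2'-ol (either C2' epimer) | COc1cc(OC)c2c(c1)OC(O)[C@@]1(Cc3ccc(OC)c(OC)c31)C2
F6 | step 7 | 2-{[(7S)-7-(hydroxymethyl)-4,5-dimethoxybicyclo[4.2.0]octa-1,3,5-trien-7-yl]methyl}-3,5-dimethoxyphenol | COc1cc(OC)c(C[C@@]2(CO)Cc3ccc(OC)c(OC)c32)c(O)c1
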